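**Retrosynthetic overview**
1. Jezonodione 12 ⇐ diacetate 11 (ester cleavage only).
2. 11 ⇐ piceatannol 3 (catechol masked in the flask as phenylboronate 7) + stilbene o-quinone 6, joined first through a C–O bond: a resorcinol oxygen adds to the styryl-bearing quinone carbon, giving aryl quinol ether 8 with a quaternary C–O stereocentre set by a chiral phosphoric acid.
3. That C–O bond is then traded for the two C–C bonds: aromatic Claisen shift (C5–C6), then Michael closure onto the unveiled quinone methide (C1–C7).
4. Ring order: the cyclopentane ring (C1, C8, C5, C6, C7) closes last; this turns the resorcinol ring into the cyclohexenedione ring of the bicyclo[3.2.1]octane, while the quinonoid ring returns to a catechol.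
5. 6 ⇐ resveratrol 3,5-diacetate 5 (IBX) ⇐ resveratrol triacetate 4 (lipase); 3 ⇐ resveratrol 1 (IBX, then dithionite).

Assumption: core locants are those of bicyclo[3.2.1]oct-3-ene-2,8-dione (target = 1S,5R,6R,7R); the phosphoric acid is taken as whichever enantiomer gives this series, and the first run settles the choice.

**Route**

Step 1
Reactants: 1 resveratrol
Product: 3 piceatannol, via piceatannol o-quinone 2 (not isolated)
Conditions: IBX (1.1 equiv), MeOH, −25 °C, 1 h; then Na2S2O4 (3 equiv), H2O, −25 °C → rt
Reagents that add atoms: IBX (2-iodoxybenzoic acid), O=C1OI(O)(=O)c2ccccc12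
Why: IBX ortho-oxygenation of phenols delivers oxygen next to the free 4-OH of the electron-rich 4-hydroxystyryl ring to give o-quinone 2, which dithionite reduces in the same flask to the catechol; no stereocentre is formed.

Step 2
Reactants: 4 resveratrol triacetate
Product: 5 resveratrol 3,5-diacetate
Conditions: Candida antarctica lipase B (immobilised), n-BuOH (5 equiv), t-BuOMe, 40 °C
Reagents that add atoms: none
Why: Lipase-catalysed transesterification (alcoholysis) is regioselective for the acetate on the unhindered 4-acetoxyphenyl ring and leaves both resorcinol acetates; no stereocentre is formed.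

Step 3
Reactants: 5 resveratrol 3,5-diacetate
Product: 6 stilbene o-quinone diacetate
Conditions: IBX (1.05 equiv), DMF, −20 → 0 °C; cold CH2Cl2/aq. NaHCO3 wash, Na2SO4, solution used at once
Reagents that add atoms: IBX (2-iodoxybenzoic acid), O=C1OI(O)(=O)c2ccccc12
Why: IBX phenol-to-o-quinone oxidation occurs ortho to the only free OH, while the aryl acetates and the stilbene double bond are inert to IBX at low temperature; no stereocentre is formed.

Step 4
Reactants: 3 piceatannol (1.5 equiv), 6 stilbene o-quinone diacetate
Product: 11 jezonodione diacetate, via piceatannol phenylboronate 7 (not isolated), via aryl quinol ether 8 (not isolated), via quinone methide dienone 9 (not isolated), via cycloadduct bis(phenylboronate) 10 (not isolated)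
Conditions: 3, PhB(OH)2 (2.7 equiv), 4 Å MS, CH2Cl2/t-BuOMe 4:1, rt, 1 h; 3,3'-bis(2,4,6-triisopropylphenyl)-1,1'-binaphthyl-2,2'-diyl hydrogen phosphate [TRIP, 10 mol %; the enantiomer that gives (4R)-8], −45 °C, 6 added over 4 h, then −20 °C, 12 h; aq. NaH2PO4 work-up
Reagents that add atoms: none
Why: Proposed new method: a chiral-phosphoric-acid-catalysed dearomative oxa-Michael/aromatic Claisen/Michael cascade in which the acid hydrogen-bonds the dione of 6 and one resorcinol O–H of 7 (catechol masked as boronate, so 6 is the only quinone) and guides that oxygen onto the styryl-bearing quinone carbon to form the quaternary C–O bond of 8 (4R), the doubly allylic aryl ether then undergoes a charge-accelerated chair [3,3] shift to the ring carbon para to the second OH (E-alkene, both H pseudo-axial), which transfers the C–O stereocentre to C5 and C6 (5R,6R, C6-aryl on the C8 side) and unveils quinone methide 9, and the vinylogous acid of the resorcinol-derived ring closes by 5-(enolexo)-exo-trig Michael addition from C1 to the methide carbon anti to the C6-aryl (7R, the bridge fixes 1S) before the dienone can tautomerise, the new catechol being capped as boronate 10; closest known reaction types are the Brønsted-acid-catalysed mixed-ketal formation/[3,3] shift in couplings of quinone monoketals with naphthols and the alkylative dearomatisation–annulation of phloroglucinols.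

Step 5
Reactants: 11 jezonodione diacetate
Product: 12 jezonodione
Conditions: HCl (1.25 M in MeOH), 0 °C → rt
Reagents that add atoms: none
Why: Acid-catalysed transesterification (methanolysis) removes the two aryl acetates without alkoxide, which would cleave the non-enolisable bridged 1,3-diketone by retro-Claisen reaction; the bridgehead and benzylic stereocentres cannot epimerise under these conditions.

**Compound list**

1 | resveratrol, 5-[(E)-2-(4-hydroxyphenyl)ethenyl]benzene-1,3-diol | Oc1ccc(/C=C/c2cc(O)cc(O)c2)cc1 | starting material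
2 | piceatannol o-quinone, 4-[(E)-2-(3,5-dihydroxyphenyl)ethenyl]cyclohexa-3,5-diene-1,2-dione (formed in the flask) | O=C1C=CC(/C=C/c2cc(O)cc(O)c2)=CC1=O | intermediate
3 | piceatannol, 4-[(E)-2-(3,5-dihydroxyphenyl)ethenyl]benzene-1,2-diol | Oc1cc(O)cc(/C=C/c2ccc(O)c(O)c2)c1 | intermediate
4 | resveratrol triacetate, (E)-3,5,4'-triacetoxystilbene | CC(=O)Oc1ccc(/C=C/c2cc(OC(C)=O)cc(OC(C)=O)c2)cc1 | starting material
5 | resveratrol 3,5-diacetate, 5-[(E)-2-(4-hydroxyphenyl)ethenyl]-1,3-phenylene diacetate | CC(=O)Oc1cc(OC(C)=O)cc(/C=C/c2ccc(O)cc2)c1 | intermediate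
6 | stilbene o-quinone diacetate, 5-[(E)-2-(3,4-dioxocyclohexa-1,5-dien-1-yl)ethenyl]-1,3-phenylene diacetate | CC(=O)Oc1cc(OC(C)=O)cc(/C=C/C2=CC(=O)C(=O)C=C2)c1 | intermediate
7 | piceatannol phenylboronate, 5-[(E)-2-(2-phenyl-1,3,2-benzodioxaborol-5-yl)ethenyl]benzene-1,3-diol (formed in the flask) | Oc1cc(O)cc(/C=C/c2ccc3OB(c4ccccc4)Oc3c2)c1 | intermediate
8 | aryl quinol ether, (4R)-2-hydroxy-4-[(E)-2-(3,5-diacetoxyphenyl)ethenyl]-4-{3-hydroxy-5-[(E)-2-(2-phenyl-1,3,2-benzodioxaborol-5-yl)ethenyl]phenoxy}cyclohexa-2,5-dien-1-one (formed in the flask) | Oc1cc(O[C@@]2(/C=C/c3cc(OC(C)=O)cc(OC(C)=O)c3)C=C(O)C(=O)C=C2)cc(/C=C/c2ccc3OB(c4ccccc4)Oc3c2)c1 | intermediate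
9 | quinone methide dienone, (6R)-6-[(1R)-1-(3,5-diacetoxyphenyl)-2-(3-hydroxy-4-oxocyclohexa-2,5-dien-1-ylidene)ethyl]-3-hydroxy-5-[(E)-2-(2-phenyl-1,3,2-benzodioxaborol-5-yl)ethenyl]cyclohexa-2,4-dien-1-one, ylidene bond Z (formed in the flask) | OC1=CC(=O)[C@H]([C@H](c3cc(OC(C)=O)cc(OC(C)=O)c3)/C=C4\C=C(O)C(=O)C=C4)C(/C=C/c2ccc3OB(c4ccccc4)Oc3c2)=C1 | intermediate
10 | cycloadduct bis(phenylboronate), compound 11 with both catechols closed as 2-phenyl-1,3,2-benzodioxaboroles (formed in the flask) | O=C1C=C(/C=C/c2ccc3OB(c4ccccc4)Oc3c2)[C@@H]2C(=O)[C@H]1[C@H](c1ccc3OB(c4ccccc4)Oc3c1)[C@H]2c1cc(OC(C)=O)cc(OC(C)=O)c1 | intermediate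
11 | jezonodione diacetate, 5-[(1S,5R,6R,7R)-7-(3,4-dihydroxyphenyl)-4-[(E)-2-(3,4-dihydroxyphenyl)ethenyl]-2,8-dioxobicyclo[3.2.1]oct-3-en-6-yl]-1,3-phenylene diacetate | O=C1C=C(/C=C/c2ccc(O)c(O)c2)[C@@H]2C(=O)[C@H]1[C@H](c1ccc(O)c(O)c1)[C@H]2c1cc(OC(C)=O)cc(OC(C)=O)c1 | intermediate
12 | jezonodione, (1S,5R,6R,7R)-7-(3,4-dihydroxyphenyl)-6-(3,5-dihydroxyphenyl)-4-[(E)-2-(3,4-dihydroxyphenyl)ethenyl]bicyclo[3.2.1]oct-3-ene-2,8-dione (aryl groups trans, C6-aryl on the side of the C8 bridge) | O=C1C=C(/C=C/c2ccc(O)c(O)c2)[C@@H]2C(=O)[C@H]1[C@H](c1ccc(O)c(O)c1)[C@H]2c1cc(O)cc(O)c1 | target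

**Step count**

Total: 5 steps. Longest linear sequence: 4 steps (4 → 5 → 6 → 11 → 12).

**Steps most likely to fail, with fallbacks**

Step 4 (new cascade). Failure modes:
- the aryl group may migrate to the carbon between the two oxygens, giving the regioisomeric bicycle;
- oxygen or carbon may add at unsubstituted quinone carbons, giving diaryl ethers or biaryls;
- the quinone may undergo hetero-Diels–Alder addition to a stilbene double bond;
- the dienone 9 may tautomerise to the dihydrobenzofuran series before ring closure;
- enantiocontrol may be poor.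

Fallback with known chemistry, setting out from 3 and coming back at 12: unprotected piceatannol 3 is submitted to biomimetic one-electron phenol coupling with FeCl3·6H2O in acetone/water at rt, the conditions that join hydroxystilbenes between the olefinic carbon of one unit and the resorcinol ring of the other. The dehydrodimer fraction is separated by reversed-phase chromatography to give jezonodione as the racemate, that is 12 together with ent-jezonodione F1. The racemate is resolved by preparative HPLC on a chiral stationary phase. This is expected to be low-yielding but is only two operations.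

Step 3 (handling a reactive stilbene o-quinone). Fallback setting out from 5 and coming back at 6: the IBX oxidation of 5 is run in MeOH at −25 °C and quenched in the flask with Na2S2O4, as in step 1, to give the bench-stable catechol 3,5-di-O-acetylpiceatannol F2, which can be purified and stored. Immediately before step 4, F2 is oxidised with Ag2O (2 equiv) and Na2SO4 in CH2Cl2 at 0 °C and filtered through Celite. A neutral, reagent-free solution of 6 then enters step 4 without any aqueous handling of the quinone.

Step 5 (the strained non-enolisable 1,3-diketone, the enone and three electron-rich rings may not tolerate ester cleavage). Fallback setting out from 1 and coming back at 12: the acetates are left out altogether. Resveratrol 1 is oxidised with IBX as in step 1 but without the dithionite quench, and the cold solution of piceatannol o-quinone 2 is washed free of 2-iodobenzoic acid. It is added over 8 h to phenylboronate 7 (3 equiv) and the same catalyst, so that the quinone stays dilute and meets 7 before its own resorcinol ring. The cascade then runs through aryl quinol ether with free resorcinol F3, quinone methide dienone with free resorcinol F4 and jezonodione bis(phenylboronate) F5. Aqueous work-up gives 12 directly, and surplus 3 is recovered.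

**Further compounds**

F1 | step 4 | ent-jezonodione | O=C1C=C(/C=C/c2ccc(O)c(O)c2)[C@H]2C(=O)[C@@H]1[C@@H](c1ccc(O)c(O)c1)[C@@H]2c1cc(O)cc(O)c1
F2 | step 3 | 3,5-di-O-acetylpiceatannol | CC(=O)Oc1cc(OC(C)=O)cc(/C=C/c2ccc(O)c(O)c2)c1
F3 | step 5 | aryl quinol ether with free resorcinol | Oc1cc(O[C@@]2(/C=C/c3cc(O)cc(O)c3)C=C(O)C(=O)C=C2)cc(/C=C/c2ccc3OB(c4ccccc4)Oc3c2)c1
F4 | step 5 | quinone methide dienone with free resorcinol | OC1=CC(=O)[C@H]([C@H](c3cc(O)cc(O)c3)/C=C4\C=C(O)C(=O)C=C4)C(/C=C/c2ccc3OB(c4ccccc4)Oc3c2)=C1
F5 | step 5 | jezonodione bis(phenylboronate) | O=C1C=C(/C=C/c2ccc3OB(c4ccccc4)Oc3c2)[C@@H]2C(=O)[C@H]1[C@H](c1ccc3OB(c4ccccc4)Oc3c1)[C@H]2c1cc(O)cc(O)c1
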